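The route rests on breaking the C1'–O bond last. C1' is the carbinol carbon of the side chain on C1 of the tetralin ring. It is tied through the C2'=C3' alkene to the para position of the 4-hydroxyphenyl ring, so it is the far end of an extended p-quinone methide. Oxidising the free phenol of a cis-1-cinnamyl-6,7-dimethoxytetralin makes C1' electrophilic. The tert-butyl carbonate on the adjacent ring carbinol C2 then delivers its carbonyl oxygen there. One operation forms the C1'–O bond, a six-membered cyclic carbonate and the third stereocentre. The precursor carries only the two cis ring stereocentres, set together by dynamic kinetic resolution of a 1-cinnamyl-2-tetralone.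

Key step: step 7

Assumption: the (R,R) catalyst of step 4 is assigned from the aryl-ketone mnemonic, with the branched C1 side that carries the fused arene in the place of the aryl group; the sense should be checked on 9 and the (S,S) catalyst taken if it is reversed.

Step 1
Reactants: 1 4-(tert-butyldimethylsilyloxy)benzaldehyde; 2 vinylmagnesium bromide
Product: 4 rac-1-[4-(tert-butyldimethylsilyloxy)phenyl]prop-2-en-1-yl acetate, via bromomagnesium alkoxide 3 (not isolated)
Conditions: 2 (1.1 equiv), THF, −78 → 0 °C; then Ac2O (1.5 equiv), 0 °C → rt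
Reagents that add atoms: acetic anhydride, CC(=O)OC(C)=O
Why: Grignard 1,2-addition to the aldehyde followed by O-acylation of the magnesium alkoxide in the same flask gives a storable allyl donor in place of a labile 4-oxygenated cinnamyl halide, and the new carbinol centre may stay racemic because it is erased in the π-allyl complex of step 3.

Step 2
Reactants: 5 6,7-dimethoxy-2-tetralone
Product: 6 1-(6,7-dimethoxy-3,4-dihydronaphthalen-2-yl)pyrrolidine
Conditions: pyrrolidine (1.3 equiv), toluene, Dean–Stark reflux, N2; evaporation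
Reagents that add atoms: pyrrolidine, C1CCNC1
Why: Stork enamine condensation, in which a 2-tetralone gives only the C1=C2 enamine that is conjugated with the arene, so that C1 becomes the sole nucleophilic carbon.

Step 3
Reactants: 6 1-(6,7-dimethoxy-3,4-dihydronaphthalen-2-yl)pyrrolidine; 4 rac-1-[4-(tert-butyldimethylsilyloxy)phenyl]prop-2-en-1-yl acetate
Product: 8 rac-1-{(E)-3-[4-(tert-butyldimethylsilyloxy)phenyl]prop-2-en-1-yl}-6,7-dimethoxy-3,4-dihydronaphthalen-2(1H)-one, via C-allylated iminium acetate 7 (not isolated)
Conditions: 6 (1.15 equiv), Pd(PPh3)4 (3 mol %), THF, rt → 40 °C, N2; then AcOH/NaOAc/H2O, rt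
Reagents that add atoms: water, O
Why: Tsuji–Trost allylation of a preformed enamine, in which Pd(0) ionises the branched acetate to the 1-aryl-π-allyl complex, the soft enamine carbon attacks the unsubstituted terminus to give the linear (E)-cinnamyl product, reversible N-allylation drains to C-allylation, the strained alkylated enamine resists a second allylation, and buffered hydrolysis frees a ketone whose C1 centre is racemic and labile by design.

Step 4
Reactants: 8 rac-1-{(E)-3-[4-(tert-butyldimethylsilyloxy)phenyl]prop-2-en-1-yl}-6,7-dimethoxy-3,4-dihydronaphthalen-2(1H)-one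
Product: 9 (1S,2R)-1-{(E)-3-[4-(tert-butyldimethylsilyloxy)phenyl]prop-2-en-1-yl}-6,7-dimethoxy-1,2,3,4-tetrahydronaphthalen-2-ol (cis)
Conditions: RuCl[(R,R)-TsDPEN](p-cymene) (2 mol %), HCO2H/Et3N (1:1), CH2Cl2, 30 °C, N2
Reagents that add atoms: none
Why: Noyori–Ikariya asymmetric transfer hydrogenation under dynamic kinetic resolution, in which the benzylic α-keto C1–H enolises fast in the amine-rich medium so that both enantiomers of 8 interconvert, hydride reaches C2 anti to the pseudoaxial C1 side chain (cis), and the (R,R) catalyst selects the Si face of the (1S)-ketone, which sets C1 (S) and C2 (R) together and leaves the isolated styrenyl alkene and the aryl silyl ether untouched.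

Step 5
Reactants: 9 (1S,2R)-alcohol; 10 di-tert-butyl dicarbonate
Product: 11 tert-butyl (1S,2R)-1-{(E)-3-[4-(tert-butyldimethylsilyloxy)phenyl]prop-2-en-1-yl}-6,7-dimethoxy-1,2,3,4-tetrahydronaphthalen-2-yl carbonate
Conditions: 10 (1.5 equiv), DMAP (0.3 equiv), MeCN, rt
Reagents that add atoms: none
Why: DMAP-catalysed O-tert-butoxycarbonylation of a secondary alcohol, which touches only the O–H bond and so leaves C1 and C2 unchanged.

Step 6
Reactants: 11 silyl-protected tert-butyl carbonate
Product: 12 tert-butyl (1S,2R)-1-[(E)-3-(4-hydroxyphenyl)prop-2-en-1-yl]-6,7-dimethoxy-1,2,3,4-tetrahydronaphthalen-2-yl carbonate (cis)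
Conditions: TBAF (1.1 equiv), AcOH (1.2 equiv), THF, 0 °C
Reagents that add atoms: none
Why: Fluoride desilylation of an aryl silyl ether, buffered with acetic acid so that the phenoxide is protonated at once and the Boc carbonate is neither transferred nor cleaved.

Step 7
Reactants: 12 tert-butyl (1S,2R)-1-[(E)-3-(4-hydroxyphenyl)prop-2-en-1-yl]-6,7-dimethoxy-1,2,3,4-tetrahydronaphthalen-2-yl carbonate
Product: 14 (1S,2R,1'R)-cyclic carbonate of the target 1,3-diol (cis-fused 1,3-dioxan-2-one spanning O–C1' and O–C2 that bears an equatorial (E)-4-hydroxystyryl group at C1'), via vinylogous quinone methide 13 (not isolated)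
Conditions: DDQ (1.0 equiv, slow addition), 4 Å MS, CH2Cl2 (0.01 M), −30 → 0 °C; cold filtration, no basic wash
Reagents that add atoms: none
Why: Proposed new method: DDQ removes the phenolic hydrogen and a hydride from the cinnamylic C1'–H of 12 to give the extended quinone methide 13 (or its O-protonated ion pair with the reduced quinone), which is electrophilic at C3' and C1'; the Boc carbonyl oxygen adds at C1', the six-membered ring rearomatises to the phenol, and the tert-butoxy-dioxanylium ion sheds isobutene. The closest known reaction types are the DDQ or Ag2O oxidation of 4-propenyl- and 4-allylphenols to extended quinone methides that O-nucleophiles capture at the γ-carbon, and the neighbouring-group capture of cationic carbon by tert-butyl carbonates to give cyclic carbonates, but their union in one substrate is untested. The 1,3-dioxan-2-one closes 6-exo-trig as a 1,8-conjugate addition. C1' is controlled by a chair transition state built on the ground-state half-chair of the cis-tetralin (C1' pseudoaxial to escape the C8–H peri contact, C2–O equatorial), in which C1–H eclipses C1'=C2' (least A1,3 strain) and the dienone arm is equatorial, so the C–O bond forms on the face that leaves the styryl group trans to C8a and C3, that is (1'R). Attack at C1' instead of C3' follows from ring size (six atoms against eight with an E-alkene inside the ring), and chemoselectivity follows from the free phenol being far easier to oxidise than the veratrole ring. Slow addition of a single equivalent of DDQ, high dilution and sieves are meant to hold back further oxidation of the still oxidisable product, intermolecular phenol capture, water capture and proton loss from C1.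

Step 8
Reactants: 14 (1S,2R,1'R)-cyclic carbonate
Product: 15 (1S,2R)-1-[(1R,2E)-1-hydroxy-3-(4-hydroxyphenyl)prop-2-en-1-yl]-6,7-dimethoxy-1,2,3,4-tetrahydronaphthalen-2-ol (target)
Conditions: MeLi (5 equiv), THF, −78 °C; sat aq NH4Cl at −78 °C
Reagents that add atoms: none
Why: Organolithium cleavage of a carbonate by three additions to the carbonyl carbon leaves both C–O bonds and all stereocentres intact, and it is chosen over carbonate or alkoxide bases in methanol because a free phenoxide there could expel the C1' oxygen by 1,8-elimination, whereas the aggregated lithium phenoxide at −78 °C should be too slow to do so and no leaving group remains once both oxygens are alkoxides.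

Compound list
1 | 4-(tert-butyldimethylsilyloxy)benzaldehyde | O=Cc1ccc(O[Si](C)(C)C(C)(C)C)cc1 | starting material
2 | vinylmagnesium bromide | C=C[Mg]Br | starting material
3 | bromomagnesium 1-[4-(tert-butyldimethylsilyloxy)phenyl]prop-2-en-1-olate (formed in the flask) | C=CC(O[Mg]Br)c1ccc(O[Si](C)(C)C(C)(C)C)cc1 | intermediate
4 | rac-1-[4-(tert-butyldimethylsilyloxy)phenyl]prop-2-en-1-yl acetate | CC(=O)OC(C=C)c1ccc(O[Si](C)(C)C(C)(C)C)cc1 | intermediate
5 | 6,7-dimethoxy-2-tetralone | COc1cc2CCC(=O)Cc2cc1OC | starting material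
6 | 1-(6,7-dimethoxy-3,4-dihydronaphthalen-2-yl)pyrrolidine | COc1cc2CCC(=Cc2cc1OC)N1CCCC1 | intermediate
7 | C1-allylated pyrrolidinium (iminium) acetate, racemic (formed in the flask) | COc1cc2c(cc1OC)C(C/C=C/c1ccc(O[Si](C)(C)C(C)(C)C)cc1)C(=[N+]1CCCC1)CC2.CC(=O)[O-] | intermediate
8 | rac-1-{(E)-3-[4-(tert-butyldimethylsilyloxy)phenyl]prop-2-en-1-yl}-6,7-dimethoxy-3,4-dihydronaphthalen-2(1H)-one | COc1cc2c(cc1OC)C(C/C=C/c1ccc(O[Si](C)(C)C(C)(C)C)cc1)C(=O)CC2 | intermediate
9 | (1S,2R)-1-{(E)-3-[4-(tert-butyldimethylsilyloxy)phenyl]prop-2-en-1-yl}-6,7-dimethoxy-1,2,3,4-tetrahydronaphthalen-2-ol (cis) | COc1cc2c(cc1OC)[C@H](C/C=C/c1ccc(O[Si](C)(C)C(C)(C)C)cc1)[C@H](O)CC2 | intermediate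
10 | di-tert-butyl dicarbonate | CC(C)(C)OC(=O)OC(=O)OC(C)(C)C | starting material
11 | tert-butyl (1S,2R)-1-{(E)-3-[4-(tert-butyldimethylsilyloxy)phenyl]prop-2-en-1-yl}-6,7-dimethoxy-1,2,3,4-tetrahydronaphthalen-2-yl carbonate | COc1cc2c(cc1OC)[C@H](C/C=C/c1ccc(O[Si](C)(C)C(C)(C)C)cc1)[C@H](OC(=O)OC(C)(C)C)CC2 | intermediate
12 | tert-butyl (1S,2R)-1-[(E)-3-(4-hydroxyphenyl)prop-2-en-1-yl]-6,7-dimethoxy-1,2,3,4-tetrahydronaphthalen-2-yl carbonate (key-step precursor) | COc1cc2c(cc1OC)[C@H](C/C=C/c1ccc(O)cc1)[C@H](OC(=O)OC(C)(C)C)CC2 | intermediate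
13 | tert-butyl (1S,2R)-6,7-dimethoxy-1-[(E)-3-(4-oxocyclohexa-2,5-dien-1-ylidene)prop-1-en-1-yl]-1,2,3,4-tetrahydronaphthalen-2-yl carbonate (vinylogous quinone methide, formed in the flask) | COc1cc2c(cc1OC)[C@H](/C=C/C=C1C=CC(=O)C=C1)[C@H](OC(=O)OC(C)(C)C)CC2 | intermediate
14 | (1S,2R,1'R)-cyclic carbonate of the target diol: cis-fused 1,3-dioxan-2-one over O–C1' and O–C2, (E)-4-hydroxystyryl at C1' trans to C8a and C3 (key-step product) | COc1cc2c(cc1OC)[C@@H]3[C@@H](/C=C/c1ccc(O)cc1)OC(=O)O[C@@H]3CC2 | intermediate
15 | (1S,2R)-1-[(1R,2E)-1-hydroxy-3-(4-hydroxyphenyl)prop-2-en-1-yl]-6,7-dimethoxy-1,2,3,4-tetrahydronaphthalen-2-ol | COc1cc2c(cc1OC)[C@H]([C@H](O)/C=C/c1ccc(O)cc1)[C@H](O)CC2 | target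

Total step count: 8.
Longest linear sequence: 7 steps (5 → 6 → 8 → 9 → 11 → 12 → 14 → 15). The arm from 1 through 4 is equally long.

Steps most likely to fail

**Step 7.**
- What may go wrong: the quinone methide may lose the C1 proton, which means tautomerisation into conjugation, then loss of the carbonate and aromatisation. It may instead be captured intermolecularly by phenol or by the reduced quinone, or the product may re-ionise at C1'.
- Fallback with known chemistry only, from 9 back to 15: Riley allylic hydroxylation of 9 (cat SeO2, TBHP, CH2Cl2) at its only allylic methylene should give the C1'-epimeric diol F1. MnO2 (CH2Cl2, rt) oxidises only the cinnamylic alcohol and gives the β-hydroxy enone F2. Evans–Saksena reduction (Me4NBH(OAc)3, MeCN/AcOH, −30 °C) delivers hydride from boron bound to the C2 hydroxyl. It should give the 1,3-anti diol, which is the TBS ether of the target F3. TBAF/AcOH (THF, 0 °C) then gives 15.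

**Step 4.**
- What may go wrong: racemisation that is slow relative to reduction would erode enantiomeric purity. So would weak face discrimination by the catalyst on a ketone with no directly attached arene.
- Fallback from 8 back to 9: substrate-controlled reduction with L-Selectride (THF, −78 °C) attacks anti to the pseudoaxial side chain and gives the racemic cis alcohol F4. Lipase-catalysed acylative kinetic resolution (Burkholderia cepacia lipase or CAL-B, vinyl acetate, MTBE) should acylate the (2R) enantiomer according to the Kazlauskas rule. This gives the (1S,2R)-acetate F5, which is separated from the unreacted (1R,2S)-alcohol. DIBAL-H (CH2Cl2, −78 °C) removes the acetyl group without touching the aryl silyl ether and gives 9.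

**Step 8.**
- What may go wrong: phenoxide-triggered 1,8-elimination of the C1' oxygen may occur before the carbonyl group is consumed, with loss of the C1' stereocentre or of the oxygen itself. Cleavage may also stop at a monoacyl stage.
- Fallback from 14 back to 15: the donor is masked first. TIPSCl and imidazole (DMF, 0 °C) give the TIPS ether of the cyclic carbonate F6. LiAlH4 (THF, 0 °C) reduces the carbonate and gives the TIPS ether of the target F7. TBAF/AcOH (THF, 0 °C) gives 15, which is safe because a hydroxyl group is not a leaving group for the phenoxide.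

Further compounds
F1 | step 7 | (1S,2R)-1-{(E)-3-[4-(tert-butyldimethylsilyloxy)phenyl]-1-hydroxyprop-2-en-1-yl}-6,7-dimethoxy-1,2,3,4-tetrahydronaphthalen-2-ol, mixture of C1' epimers | COc1cc2c(cc1OC)[C@H](C(O)/C=C/c1ccc(O[Si](C)(C)C(C)(C)C)cc1)[C@H](O)CC2
F2 | step 7 | (E)-3-[4-(tert-butyldimethylsilyloxy)phenyl]-1-[(1,2-cis)-2-hydroxy-6,7-dimethoxy-1,2,3,4-tetrahydronaphthalen-1-yl]prop-2-en-1-one, ring configuration as in 9 | COc1cc2c(cc1OC)[C@H](C(=O)/C=C/c1ccc(O[Si](C)(C)C(C)(C)C)cc1)[C@H](O)CC2
F3 | step 7 | (1S,2R,1'R)-4-O-TBS ether of the target | COc1cc2c(cc1OC)[C@H]([C@H](O)/C=C/c1ccc(O[Si](C)(C)C(C)(C)C)cc1)[C@H](O)CC2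
F4 | step 4 | racemic cis alcohol (both enantiomers) | COc1cc2c(cc1OC)[C@H](C/C=C/c1ccc(O[Si](C)(C)C(C)(C)C)cc1)[C@H](O)CC2.COc1cc2c(cc1OC)[C@@H](C/C=C/c1ccc(O[Si](C)(C)C(C)(C)C)cc1)[C@@H](O)CC2
F5 | step 4 | (1S,2R)-1-{(E)-3-[4-(tert-butyldimethylsilyloxy)phenyl]prop-2-en-1-yl}-6,7-dimethoxy-1,2,3,4-tetrahydronaphthalen-2-yl acetate | COc1cc2c(cc1OC)[C@H](C/C=C/c1ccc(O[Si](C)(C)C(C)(C)C)cc1)[C@H](OC(C)=O)CC2
F6 | step 8 | (1S,2R,1'R)-cyclic carbonate with the phenol as TIPS ether | COc1cc2c(cc1OC)[C@@H]3[C@@H](/C=C/c1ccc(O[Si](C(C)C)(C(C)C)C(C)C)cc1)OC(=O)O[C@@H]3CC2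
F7 | step 8 | (1S,2R,1'R)-4-O-TIPS ether of the target | COc1cc2c(cc1OC)[C@H]([C@H](O)/C=C/c1ccc(O[Si](C(C)C)(C(C)C)C(C)C)cc1)[C@H](O)CC2
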